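**Plan**

1. Numbering used here: ring C1 carries OH and the side chain, C2 is the ring CH2 between C1 and C3 (CHCl), C4 is CMeBr, C5 and C6 are CH2; side chain C7(=CH2)–C8H2–C9H(OH)–C10H=C11Me2.
2. Retrosynthetic cuts, in order: C8–C9 (aldol with prenal) and the C7 methylene (methylenation); the acetyl group back to an alkyne; C4–Br (HBr on an exocyclic methylene); C3–Cl (inversion of an allylic C3–OH); C1–alkynyl (acetylide on a C1 ketone); last the ring bond C2–C3 (aldol).
3. Enabling feature: C1–O and C3–Cl sit 1,3 across the C2 methylene of the six-membered ring, so with C1 as ketone and C3 as carbinol the ring is a β-ketol; reading C4(Me)Br as a methylidene makes the C3 aldehyde non-enolisable. The open chain, 2-methylidene-5-oxohexanal, comes in two steps from 1-methylcyclopentene, whose methyl group becomes ring carbon C2.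
4. Forward order: the carbocycle is closed first (C2–C3), then C1 is made quaternary, then chloride, bromide, acetyl group, and last the side chain.
5. Stereochemistry: C3 from the chiral borane in the ring closure; C1 by substrate control (OH cis to the C3 oxygen); C3–Cl by SN2 inversion; C4–Br anti to the axial C3–Cl; C9 from a second chiral boron aldol.

Key step: step 3

Assumption: the facial preference of diisopinocampheylboron enolates of methyl ketones toward enals is taken as (+)-Ipc2BCl giving the S carbinol when the alkenyl carbon outranks the enolate carbon, in both aldol steps; if it is reversed in either, the antipodal borane is used with no other change.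

**Route**

Step 1
Reactants: 1 1-methylcyclopentene
Product: 3 5-oxohexanal, via ozonide 2 (not isolated)
Conditions: O3, CH2Cl2, −78 °C; then Me2S, −78 to 23 °C
Reagents that add atoms: ozone, [O-][O+]=O
Why: Ozonolysis of the only C=C and reduction of the ozonide with Me2S open the ring to the methyl ketone and aldehyde termini; no stereocentre is formed.

Step 2
Reactants: 3 5-oxohexanal
Product: 5 2-methylidene-5-oxohexanal, via Mannich base 4 (not isolated)
Conditions: CH2=NMe2+ I− (Eschenmoser's salt), Et3N, CH2Cl2, 23 °C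
Reagents that add atoms: N,N-dimethylmethaniminium iodide, C=[N+](C)C.[I-]
Why: Mannich reaction at the aldehyde α-carbon (enolised more readily than the ketone) followed by β-elimination of dimethylamine should give the 2-substituted acrolein; no stereocentre.

Step 3
Reactants: 5 2-methylidene-5-oxohexanal
Product: 8 (3R)-3-hydroxy-4-methylidenecyclohexan-1-one, via boron enolate 6 (not isolated), via boron aldolate 7 (not isolated)
Conditions: (−)-Ipc2BCl, Et3N, Et2O, −78 to −20 °C; then MeOH, pH 7 buffer, H2O2, 0 °C
Reagents that add atoms: none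
Why: Et3N and the chloroborane enolise the methyl ketone at its methyl carbon (C2) to boron enolate 6, whose boron binds the aldehyde oxygen so that C2 adds to the carbonyl carbon C3 through a closed Zimmerman–Traxler array fused to the forming carbocycle (a bicyclo[3.3.1]-like transition state), giving aldolate 7. The closest known reaction type is the aldol addition of diisopinocampheylboron enolates of methyl ketones to enals, run here intramolecularly as in boron-mediated aldol cyclisations. The six-membered ring closes in the 6-(enolexo)-exo-trig mode. The one new stereocentre, C3, is set by the isopinocampheyl ligands on boron (reagent control), the substrate being achiral. The step needs 1,2-addition at C3 instead of 6-endo conjugate addition at the methylidene carbon, and enolisation at the methyl instead of the C6 methylene: the boron-templated cyclic transition state reaches only the carbonyl carbon, an enolate at C6 could close only a four-membered ring, and the 2-substituted acrolein has no α-hydrogen and cannot act as donor.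

Step 4
Reactants: 8 (3R)-3-hydroxy-4-methylidenecyclohexan-1-one
Product: 9 (3R)-4-methylidene-3-[(triethylsilyl)oxy]cyclohexan-1-one
Conditions: Et3SiCl, imidazole, DMF, 0 °C
Reagents that add atoms: chlorotriethylsilane, CC[Si](Cl)(CC)CC
Why: Silylation of the secondary alcohol under mild base blocks retro-aldol and E1cB loss of the β-oxygen (which would lead to p-cresol) before the ketone meets a basic nucleophile; the stereocentre is untouched.

Step 5
Reactants: 9 (3R)-4-methylidene-3-[(triethylsilyl)oxy]cyclohexan-1-one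
Product: 11 (1R,3R)-1-ethynyl-4-methylidenecyclohexane-1,3-diol, via silyl ether 10 (not isolated)
Conditions: HC≡CMgBr, CeCl3, THF, −78 °C; then 1 M HCl, THF, 23 °C
Reagents that add atoms: ethynylmagnesium bromide, C#C[Mg]Br
Why: Organocerium 1,2-addition of the weakly basic acetylide avoids enolisation, and the slim sp nucleophile adds axially when the C3 silyloxy group is equatorial and is forced onto the equatorial path when that group is axial, so both conformers should place the C1–OH cis to the C3 oxygen (1R); the acid work-up removes the secondary silyl ether.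

Step 6
Reactants: 11 (1R,3R)-1-ethynyl-4-methylidenecyclohexane-1,3-diol
Product: 12 (1R,3S)-3-chloro-1-ethynyl-4-methylidenecyclohexan-1-ol
Conditions: Ph3P, Cl3CC(O)CCl3, CH2Cl2, −20 to 0 °C
Reagents that add atoms: hexachloroacetone, ClC(Cl)(Cl)C(=O)C(Cl)(Cl)Cl
Why: Appel-type chlorination with Ph3P/hexachloroacetone converts the secondary allylic alcohol through its alkoxyphosphonium salt by SN2 attack of chloride with inversion and without allylic transposition, giving (3S); the hindered tertiary alcohol does not react and, being cis, cannot displace the activated oxygen.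

Step 7
Reactants: 12 (1R,3S)-3-chloro-1-ethynyl-4-methylidenecyclohexan-1-ol
Product: 13 {[(1R,3S)-3-chloro-1-ethynyl-4-methylidenecyclohexyl]oxy}triethylsilane
Conditions: Et3SiOTf, 2,6-lutidine, CH2Cl2, −78 to 0 °C
Reagents that add atoms: triethylsilyl trifluoromethanesulfonate, CC[Si](CC)(CC)OS(=O)(=O)C(F)(F)F
Why: Silyl triflate with a hindered pyridine base silylates the tertiary propargylic alcohol, which prevents its ionisation by HBr and makes the oxygen substituent on C1 the bulky (equatorial) one for the next step.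

Step 8
Reactants: 13 {[(1R,3S)-3-chloro-1-ethynyl-4-methylidenecyclohexyl]oxy}triethylsilane
Product: 14 {[(1R,3S,4S)-4-bromo-3-chloro-1-ethynyl-4-methylcyclohexyl]oxy}triethylsilane
Conditions: HBr (anhydrous), CH2Cl2, −78 °C, dark, BHT (cat.)
Reagents that add atoms: hydrogen bromide, Br
Why: Markovnikov ionic hydrobromination: protonation of the methylidene gives the tertiary C4 cation, and in the chair with the bulky C1 silyloxy group equatorial (slim ethynyl axial) the allylic C3–Cl is axial, so bromide should enter axially and anti to it (chloronium-like shielding of the other face), giving the trans bromochloride (4S).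

Step 9
Reactants: 14 {[(1R,3S,4S)-4-bromo-3-chloro-1-ethynyl-4-methylcyclohexyl]oxy}triethylsilane
Product: 15 1-[(1R,3S,4S)-4-bromo-3-chloro-4-methyl-1-[(triethylsilyl)oxy]cyclohexyl]ethan-1-one
Conditions: (Ph3P)AuNTf2 (cat.), 1,4-dioxane/H2O, 40 °C
Reagents that add atoms: water, O
Why: Gold-catalysed Markovnikov hydration of the terminal alkyne (π-activation, attack of water at the internal carbon, tautomerisation) unveils the methyl ketone under neutral conditions; ionisation of the tertiary bromide is retarded by the β-chlorine.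

Step 10
Reactants: 15 1-[(1R,3S,4S)-4-bromo-3-chloro-4-methyl-1-[(triethylsilyl)oxy]cyclohexyl]ethan-1-one; 16 3-methylbut-2-enal
Product: 19 (3S)-1-[(1R,3S,4S)-4-bromo-3-chloro-4-methyl-1-[(triethylsilyl)oxy]cyclohexyl]-3-hydroxy-5-methylhex-4-en-1-one, via boron enolate 17 (not isolated), via boron aldolate 18 (not isolated)
Conditions: (+)-Ipc2BCl, Et3N, Et2O, −78 to 0 °C; 16, −78 to −20 °C; then MeOH, pH 7 buffer, H2O2, 0 °C
Reagents that add atoms: none
Why: Chiral boron enolate aldol: the ketone is enolised on its only enolisable side and adds 1,2 to the enal through a closed six-membered transition state, the isopinocampheyl ligands selecting the aldehyde face that gives (S) at C9 (reagent control).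

Step 11
Reactants: 19 (3S)-1-[(1R,3S,4S)-4-bromo-3-chloro-4-methyl-1-[(triethylsilyl)oxy]cyclohexyl]-3-hydroxy-5-methylhex-4-en-1-one
Product: 20 (3S)-1-[(1R,3S,4S)-4-bromo-3-chloro-4-methyl-1-[(triethylsilyl)oxy]cyclohexyl]-5-methyl-3-[(triethylsilyl)oxy]hex-4-en-1-one
Conditions: Et3SiOTf, 2,6-lutidine, CH2Cl2, −78 °C
Reagents that add atoms: triethylsilyl trifluoromethanesulfonate, CC[Si](CC)(CC)OS(=O)(=O)C(F)(F)F
Why: Silylation of the secondary allylic alcohol guards against retro-aldol and against consumption of the titanium reagent in the next step.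

Step 12
Reactants: 20 (3S)-1-[(1R,3S,4S)-4-bromo-3-chloro-4-methyl-1-[(triethylsilyl)oxy]cyclohexyl]-5-methyl-3-[(triethylsilyl)oxy]hex-4-en-1-one
Product: 21 {[(1R,3S,4S)-4-bromo-3-chloro-4-methyl-1-[(4S)-6-methyl-4-[(triethylsilyl)oxy]hepta-1,5-dien-2-yl]cyclohexyl]oxy}triethylsilane
Conditions: Cp2Ti(μ-CH2)(μ-Cl)AlMe2, pyridine, THF, −40 to 0 °C
Reagents that add atoms: Tebbe reagent, C[Al-]1(C)C[Ti]([Cl+]1)(C2C=CC=C2)C2C=CC=C2
Why: Tebbe methylenation (titanium methylidene, [2+2] addition and cycloreversion) converts the hindered, base-sensitive β-silyloxy ketone into the 1,1-disubstituted alkene without enolisation or elimination; no stereocentre changes.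

Step 13
Reactants: 21 {[(1R,3S,4S)-4-bromo-3-chloro-4-methyl-1-[(4S)-6-methyl-4-[(triethylsilyl)oxy]hepta-1,5-dien-2-yl]cyclohexyl]oxy}triethylsilane
Product: 22 (1R,3S,4S)-4-bromo-3-chloro-1-[(4S)-4-hydroxy-6-methylhepta-1,5-dien-2-yl]-4-methylcyclohexan-1-ol
Conditions: HF·pyridine, pyridine, THF, 0 to 23 °C
Reagents that add atoms: none
Why: Buffered fluoride cleaves both triethylsilyl ethers without the basicity that would eliminate the tertiary bromide or the acidity that would ionise the allylic alcohols, giving the target.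

**Compound list**

1 | 1-methylcyclopentene | CC1=CCCC1 | starting material
2 | 1-methyl-6,7,8-trioxabicyclo[3.2.1]octane (ozonide, racemic) | CC12CCCC(OO1)O2 | intermediate
3 | 5-oxohexanal | CC(=O)CCCC=O | intermediate
4 | 2-[(dimethylamino)methyl]-5-oxohexanal (Mannich base, racemic) | CC(=O)CCC(CN(C)C)C=O | intermediate
5 | 2-methylidene-5-oxohexanal | CC(=O)CCC(=C)C=O | intermediate
6 | 5-[(diisopinocampheylboranyl)oxy]-2-methylidenehex-5-enal (boron enolate; isopinocampheyl groups from (+)-α-pinene) | C=C(CCC(=C)C=O)OB([C@@H]1C[C@@H]2C[C@H]([C@H]1C)C2(C)C)[C@@H]1C[C@@H]2C[C@H]([C@H]1C)C2(C)C | intermediate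
7 | (3R)-3-[(diisopinocampheylboranyl)oxy]-4-methylidenecyclohexan-1-one (boron aldolate) | O=C1CCC(=C)[C@H](OB([C@@H]2C[C@@H]3C[C@H]([C@H]2C)C3(C)C)[C@@H]2C[C@@H]3C[C@H]([C@H]2C)C3(C)C)C1 | intermediate
8 | (3R)-3-hydroxy-4-methylidenecyclohexan-1-one | O=C1CCC(=C)[C@H](O)C1 | intermediate
9 | (3R)-4-methylidene-3-[(triethylsilyl)oxy]cyclohexan-1-one | O=C1CCC(=C)[C@H](O[Si](CC)(CC)CC)C1 | intermediate
10 | (1R,3R)-1-ethynyl-4-methylidene-3-[(triethylsilyl)oxy]cyclohexan-1-ol | C#C[C@@]1(O)CCC(=C)[C@H](O[Si](CC)(CC)CC)C1 | intermediate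
11 | (1R,3R)-1-ethynyl-4-methylidenecyclohexane-1,3-diol | C#C[C@@]1(O)CCC(=C)[C@H](O)C1 | intermediate
12 | (1R,3S)-3-chloro-1-ethynyl-4-methylidenecyclohexan-1-ol | C#C[C@@]1(O)CCC(=C)[C@@H](Cl)C1 | intermediate
13 | {[(1R,3S)-3-chloro-1-ethynyl-4-methylidenecyclohexyl]oxy}triethylsilane | C#C[C@@]1(O[Si](CC)(CC)CC)CCC(=C)[C@@H](Cl)C1 | intermediate
14 | {[(1R,3S,4S)-4-bromo-3-chloro-1-ethynyl-4-methylcyclohexyl]oxy}triethylsilane | C#C[C@@]1(O[Si](CC)(CC)CC)CC[C@](C)(Br)[C@@H](Cl)C1 | intermediate
15 | 1-[(1R,3S,4S)-4-bromo-3-chloro-4-methyl-1-[(triethylsilyl)oxy]cyclohexyl]ethan-1-one | CC(=O)[C@@]1(O[Si](CC)(CC)CC)CC[C@](C)(Br)[C@@H](Cl)C1 | intermediate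
16 | 3-methylbut-2-enal (prenal) | CC(C)=CC=O | starting material
17 | diisopinocampheylboron enolate of 15 at its methyl carbon (isopinocampheyl groups from (−)-α-pinene) | C=C(OB([C@H]2C[C@H]3C[C@@H]([C@@H]2C)C3(C)C)[C@H]2C[C@H]3C[C@@H]([C@@H]2C)C3(C)C)[C@@]1(O[Si](CC)(CC)CC)CC[C@](C)(Br)[C@@H](Cl)C1 | intermediate
18 | diisopinocampheylborinate of 19 at the C9 oxygen (boron aldolate) | O=C(C[C@H](OB([C@H]2C[C@H]3C[C@@H]([C@@H]2C)C3(C)C)[C@H]2C[C@H]3C[C@@H]([C@@H]2C)C3(C)C)C=C(C)C)[C@@]1(O[Si](CC)(CC)CC)CC[C@](C)(Br)[C@@H](Cl)C1 | intermediate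
19 | (3S)-1-[(1R,3S,4S)-4-bromo-3-chloro-4-methyl-1-[(triethylsilyl)oxy]cyclohexyl]-3-hydroxy-5-methylhex-4-en-1-one | O=C(C[C@H](O)C=C(C)C)[C@@]1(O[Si](CC)(CC)CC)CC[C@](C)(Br)[C@@H](Cl)C1 | intermediate
20 | (3S)-1-[(1R,3S,4S)-4-bromo-3-chloro-4-methyl-1-[(triethylsilyl)oxy]cyclohexyl]-5-methyl-3-[(triethylsilyl)oxy]hex-4-en-1-one | O=C(C[C@H](O[Si](CC)(CC)CC)C=C(C)C)[C@@]1(O[Si](CC)(CC)CC)CC[C@](C)(Br)[C@@H](Cl)C1 | intermediate
21 | {[(1R,3S,4S)-4-bromo-3-chloro-4-methyl-1-[(4S)-6-methyl-4-[(triethylsilyl)oxy]hepta-1,5-dien-2-yl]cyclohexyl]oxy}triethylsilane | C=C(C[C@H](O[Si](CC)(CC)CC)C=C(C)C)[C@@]1(O[Si](CC)(CC)CC)CC[C@](C)(Br)[C@@H](Cl)C1 | intermediate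
22 | (1R,3S,4S)-4-bromo-3-chloro-1-[(4S)-4-hydroxy-6-methylhepta-1,5-dien-2-yl]-4-methylcyclohexan-1-ol | C=C(C[C@H](O)C=C(C)C)[C@@]1(O)CC[C@](C)(Br)[C@@H](Cl)C1 | target

**Step count and risks**

Total steps: 13. Longest linear sequence: 13 (from 1-methylcyclopentene).

Step 3. What may go wrong: poor enantiofacial discrimination in the constrained bicyclic transition state, reduction of the aldehyde by the chloroborane, or competing conjugate closure. Fallback: from 5, Bu2BOTf/iPr2NEt (CH2Cl2, −78 °C, buffered peroxide work-up) closes the same bond without asymmetric induction to racemic 3-hydroxy-4-methylidenecyclohexan-1-one F1. Candida antarctica lipase B with vinyl acetate should then acylate the R alcohol (the usual lipase preference, the methylidene-bearing carbon being the large group) to (1R)-2-methylidene-5-oxocyclohexyl acetate F2 and leave (3S)-3-hydroxy-4-methylidenecyclohexan-1-one F3, which is separated. The same lipase in pH 7 phosphate buffer hydrolyses F2, and the route is rejoined at 8.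

Step 8. What may go wrong: capture of the C4 cation through the other half-chair (bromide syn to chlorine), or ionisation and transposition of the allylic chloride under acid. Fallback: from 13, radical Markovnikov hydrobromination by metal-hydride hydrogen atom transfer (Co(acac)2, t-BuOOH, 1,4-cyclohexadiene, TsBr, n-PrOH, 23 °C), in which the tertiary β-chloroalkyl radical should take bromine anti to the C–Cl bond; the route is rejoined at 14 and no new compound is passed.

Step 12. What may go wrong: ionisation or methylation of the tertiary bromide by the Lewis-acidic aluminium component, or sluggish methylenation of the hindered ketone. Fallback: from 20, Peterson olefination: Me3SiCH2MgCl/CeCl3 (THF, −78 °C) adds to the ketone to give (4S)-2-[(1R,3S,4S)-4-bromo-3-chloro-4-methyl-1-[(triethylsilyl)oxy]cyclohexyl]-6-methyl-4-[(triethylsilyl)oxy]-1-(trimethylsilyl)hept-5-en-2-ol F4 (both epimers at the new carbinol carbon). Aqueous HF in MeCN at 0 °C then effects the acid-mediated elimination and removes both triethylsilyl ethers, rejoining the route at 22.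

**Further compounds**

F1 | step 3 | rac-3-hydroxy-4-methylidenecyclohexan-1-one | O=C1CCC(=C)C(O)C1
F2 | step 3 | (1R)-2-methylidene-5-oxocyclohexyl acetate | O=C1CCC(=C)[C@H](OC(C)=O)C1
F3 | step 3 | (3S)-3-hydroxy-4-methylidenecyclohexan-1-one | O=C1CCC(=C)[C@@H](O)C1
F0 | step 8 | none | none
F4 | step 12 | (4S)-2-[(1R,3S,4S)-4-bromo-3-chloro-4-methyl-1-[(triethylsilyl)oxy]cyclohexyl]-6-methyl-4-[(triethylsilyl)oxy]-1-(trimethylsilyl)hept-5-en-2-ol | C[Si](C)(C)CC(O)(C[C@H](O[Si](CC)(CC)CC)C=C(C)C)[C@@]1(O[Si](CC)(CC)CC)CC[C@](C)(Br)[C@@H](Cl)C1
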